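**Retrosynthetic overview**
1. Target 25 ⇐ desilylation of macrocycle 24 ⇐ closure of the 14-membered ring at C12–C13 by intramolecular B-alkyl Suzuki coupling of vinyl iodide 22.
2. 22 ⇐ lactol 12 by two Johnson–Claisen [3,3]-sigmatropic rearrangements (C5–C6 and C9–C10 bonds, 3Z and 7E alkenes) and a Z-selective iodo-olefination (11Z).
3. 12 (C1 and the carbinol centre set, vinyl = C14–C13) ⇐ cis-fused bicyclic ketone 5 by silyl enol ether ozonolysis ⇐ Ueno–Stork radical cyclization on enone 4.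
4. 4 ⇐ (R)-linalool 1 by ring-closing metathesis; the carbinol centre is bought and its side chain is tied into a cyclopentene so that C1 is set on a ring.
5. Ring order: temporary cyclopentene (step 1), fused oxolane acetal (step 4), cyclopentane opened (step 6), acetal opened (step 12), 14-membered carbocycle last (step 18).

Assumption: natural (R)-(−)-linalool of high enantiomeric purity is the bought chiral material; ring atoms are numbered C1–C14 as in the name of 25 (C1 carries the side chain, C4 the CH2OH).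

**Route**

Step 1
Reactants: 1 (R)-(−)-linalool
Product: 2 (1R)-1-methylcyclopent-2-en-1-ol
Conditions: second-generation Grubbs catalyst RuCl2(=CHPh)(PCy3)(H2IMes) (1 mol %), CH2Cl2, 40 °C
Reagents that add atoms: none
Why: Ring-closing metathesis between the vinyl group and the trisubstituted alkene expels 2-methylpropene and closes the cyclopentene, leaving the bought carbinol stereocentre untouched.

Step 2
Reactants: 2 (1R)-1-methylcyclopent-2-en-1-ol
Product: 3 (1R)-1-(2-bromo-1-ethoxyethoxy)-1-methylcyclopent-2-ene (both epimers at the acetal carbon)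
Conditions: N-bromosuccinimide, ethyl vinyl ether, 2,6-lutidine (cat.), CH2Cl2, −40 → 0 °C
Reagents that add atoms: ethyl vinyl ether C=COCC; N-bromosuccinimide O=C1CCC(=O)N1Br
Why: Bromoetherification of the enol ether (bromonium ion opened by the tertiary alcohol) installs the Ueno–Stork bromoacetal tether on the carbinol oxygen without touching the stereocentre.

Step 3
Reactants: 3 (1R)-1-(2-bromo-1-ethoxyethoxy)-1-methylcyclopent-2-ene
Product: 4 (4R)-4-(2-bromo-1-ethoxyethoxy)-4-methylcyclopent-2-en-1-one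
Conditions: Rh2(cap)4 (dirhodium tetracaprolactamate, 1 mol %), tBuOOH, K2CO3, CH2Cl2, rt
Reagents that add atoms: tert-butyl hydroperoxide CC(C)(C)OO
Why: Radical allylic oxidation (peroxyl H-abstraction, then trapping at the less hindered allyl terminus) turns the only allylic CH2 into the enone carbonyl under basic conditions that spare the acid-labile tertiary acetal.

Step 4
Reactants: 4 (4R)-4-(2-bromo-1-ethoxyethoxy)-4-methylcyclopent-2-en-1-one
Product: 5 (3aS,6aR)-2-ethoxy-6a-methylhexahydro-2H-cyclopenta[b]furan-5(3H)-one (cis-fused; both epimers at C2)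
Conditions: Bu3SnH, AIBN (cat.), benzene, 80 °C, slow addition
Reagents that add atoms: none
Why: In this Ueno–Stork radical cyclization the primary radical adds 5-exo-trig to the enone β-carbon, and because the two fused five-membered rings can only be cis-fused the new C1–C2 bond forms on the face of the tether oxygen, which sets C1 from the linalool-derived carbinol centre.

Step 5
Reactants: 5 (3aS,6aR)-2-ethoxy-6a-methylhexahydro-2H-cyclopenta[b]furan-5(3H)-one
Product: 6 {[(3aS,6aR)-2-ethoxy-6a-methyl-3,3a,6,6a-tetrahydro-2H-cyclopenta[b]furan-5-yl]oxy}trimethylsilane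
Conditions: LiN(iPr)2, Me3SiCl, THF, −78 °C
Reagents that add atoms: chlorotrimethylsilane C[Si](C)(C)Cl
Why: Kinetic enolization with in situ O-silylation removes a proton from the α-CH2 remote from the quaternary carbon, giving the silyl enol ether on the ring-fusion side.

Step 6
Reactants: 6 {[(3aS,6aR)-2-ethoxy-6a-methyl-3,3a,6,6a-tetrahydro-2H-cyclopenta[b]furan-5-yl]oxy}trimethylsilane
Product: 7 2-[(2R,3R)-5-ethoxy-3-formyl-2-methyloxolan-2-yl]acetic acid
Conditions: O3, CH2Cl2, −78 °C; then Me2S; aq. NaHCO3 work-up, then mild acidification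
Reagents that add atoms: ozone [O-][O+]=O
Why: Ozonolysis of the electron-rich silyl enol ether, the only C=C present, opens the cyclopentane to the C14 aldehyde and (through the silyl ester) the carboxylic acid without touching a stereocentre.

Step 7
Reactants: 7 2-[(2R,3R)-5-ethoxy-3-formyl-2-methyloxolan-2-yl]acetic acid
Product: 8 2-[(2R,3S)-5-ethoxy-3-ethenyl-2-methyloxolan-2-yl]acetic acid
Conditions: Ph3PCH3Br, KN(SiMe3)2 (3 equiv of ylide), THF, −78 → 0 °C
Reagents that add atoms: methyltriphenylphosphonium bromide C[P+](c1ccccc1)(c1ccccc1)c1ccccc1.[Br-]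
Why: Wittig methylenation of the aldehyde (the carboxylate is inert) at low temperature gives the vinyl group C14=C13 without epimerizing C1.

Step 8
Reactants: 8 2-[(2R,3S)-5-ethoxy-3-ethenyl-2-methyloxolan-2-yl]acetic acid
Product: 9 2-[(2R,3S)-5-ethoxy-3-ethenyl-2-methyloxolan-2-yl]ethan-1-ol
Conditions: LiAlH4, THF, 0 °C → rt
Reagents that add atoms: none
Why: Hydride reduction of the carboxylic acid gives the primary alcohol, and the acetal and the alkene are inert to LiAlH4.

Step 9
Reactants: 9 2-[(2R,3S)-5-ethoxy-3-ethenyl-2-methyloxolan-2-yl]ethan-1-ol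
Product: 10 (2R,3S)-5-ethoxy-3-ethenyl-2-(2-iodoethyl)-2-methyloxolane
Conditions: I2, PPh3, imidazole, CH2Cl2, 0 °C
Reagents that add atoms: iodine II
Why: Appel-type iodination of the unhindered primary alcohol proceeds under imidazole-buffered conditions that keep the acetal intact.

Step 10
Reactants: 10 (2R,3S)-5-ethoxy-3-ethenyl-2-(2-iodoethyl)-2-methyloxolane
Product: 12 (4S,5R)-4-ethenyl-5-methyl-5-(4-methylpent-3-en-1-yl)oxolan-2-ol (lactol; both anomers), via ethyl acetal 11 (not isolated)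
Conditions: (CH3)2C=CHMgBr, Li2CuCl4 (5 mol %), THF, −20 → 0 °C; then 1 M HCl, THF, rt
Reagents that add atoms: (2-methylprop-1-en-1-yl)magnesium bromide CC(C)=C[Mg]Br; water O
Why: Copper-catalysed (Kochi-type) cross-coupling of the primary iodide and the alkenyl Grignard reagent rebuilds the 4-methylpent-3-enyl chain, and the acidic work-up hydrolyses the ethyl acetal to the lactol.

Step 11
Reactants: 13 2-bromoprop-2-en-1-ol
Product: 14 [(2-bromoprop-2-en-1-yl)oxy](tert-butyl)dimethylsilane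
Conditions: tBuMe2SiCl, imidazole, DMF, rt
Reagents that add atoms: tert-butyl(chloro)dimethylsilane CC(C)(C)[Si](C)(C)Cl
Why: Imidazole-mediated silylation protects the primary allylic alcohol that becomes the C4 hydroxymethyl group.

Step 12
Reactants: 12 (4S,5R)-4-ethenyl-5-methyl-5-(4-methylpent-3-en-1-yl)oxolan-2-ol; 14 [(2-bromoprop-2-en-1-yl)oxy](tert-butyl)dimethylsilane
Product: 16 (5S,6R)-2-({[tert-butyl(dimethyl)silyl]oxy}methyl)-5-ethenyl-6,10-dimethylundeca-1,9-diene-3,6-diol (both C3 epimers), via alkenylchromium dichloride 15 (not isolated)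
Conditions: CrCl2 (6 equiv), NiCl2 (2 mol %), DMF, rt
Reagents that add atoms: none
Why: In this Nozaki–Hiyama–Kishi reaction the alkenylchromium species adds chemoselectively to the open hydroxy-aldehyde form of the lactol to form C3–C4, and the new carbinol centre is consumed in the next step so its configuration does not matter.

Step 13
Reactants: 16 (5S,6R)-2-({[tert-butyl(dimethyl)silyl]oxy}methyl)-5-ethenyl-6,10-dimethylundeca-1,9-diene-3,6-diol
Product: 17 ethyl (4Z,7S,8R)-4-({[tert-butyl(dimethyl)silyl]oxy}methyl)-7-ethenyl-8-hydroxy-8,12-dimethyltrideca-4,11-dienoate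
Conditions: MeC(OEt)3, EtCO2H (cat.), xylene, 135 °C
Reagents that add atoms: triethyl orthoacetate CCOC(C)(OCC)OCC
Why: The Johnson–Claisen [3,3]-sigmatropic rearrangement of the ketene acetal of the secondary allylic alcohol forms C5–C6 through a chair transition state with the C3 substituent equatorial, which places C2 trans to C5 and cis to CH2OSi (the 3Z geometry of the target).

Step 14
Reactants: 17 ethyl (4Z,7S,8R)-4-({[tert-butyl(dimethyl)silyl]oxy}methyl)-7-ethenyl-8-hydroxy-8,12-dimethyltrideca-4,11-dienoate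
Product: 19 (6Z,9S,10R)-6-({[tert-butyl(dimethyl)silyl]oxy}methyl)-9-ethenyl-2,10,14-trimethylpentadeca-1,6,13-triene-3,10-diol (both C3 epimers), via C7 aldehyde 18 (not isolated)
Conditions: iBu2AlH (2.2 equiv), CH2Cl2, −78 °C; then CH2=C(CH3)MgBr, THF, −78 → 0 °C
Reagents that add atoms: isopropenylmagnesium bromide CC(=C)[Mg]Br
Why: Low-temperature ester reduction stops at the aluminium hemiacetal, and the aldehyde it releases is trapped in the same flask by Grignard 1,2-addition, giving a carbinol centre that is again consumed in the following Claisen step.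

Step 15
Reactants: 19 (6Z,9S,10R)-6-({[tert-butyl(dimethyl)silyl]oxy}methyl)-9-ethenyl-2,10,14-trimethylpentadeca-1,6,13-triene-3,10-diol
Product: 20 ethyl (4E,8Z,11S,12R)-8-({[tert-butyl(dimethyl)silyl]oxy}methyl)-11-ethenyl-12-hydroxy-4,12,16-trimethylheptadeca-4,8,15-trienoate
Conditions: MeC(OEt)3, EtCO2H (cat.), xylene, 135 °C
Reagents that add atoms: triethyl orthoacetate CCOC(C)(OCC)OCC
Why: The second Johnson–Claisen [3,3]-sigmatropic rearrangement forms C9–C10 and, through the chair transition state with the C7 substituent equatorial, the 7E trisubstituted alkene.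

Step 16
Reactants: 20 ethyl (4E,8Z,11S,12R)-8-({[tert-butyl(dimethyl)silyl]oxy}methyl)-11-ethenyl-12-hydroxy-4,12,16-trimethylheptadeca-4,8,15-trienoate
Product: 21 (4E,8Z,11S,12R)-8-({[tert-butyl(dimethyl)silyl]oxy}methyl)-11-ethenyl-12-hydroxy-4,12,16-trimethylheptadeca-4,8,15-trienal
Conditions: iBu2AlH (2.1 equiv), CH2Cl2, −78 °C
Reagents that add atoms: none
Why: Partial ester reduction at −78 °C stops at the stable tetrahedral aluminate, which gives the C11 aldehyde on work-up.

Step 17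
Reactants: 21 (4E,8Z,11S,12R)-8-({[tert-butyl(dimethyl)silyl]oxy}methyl)-11-ethenyl-12-hydroxy-4,12,16-trimethylheptadeca-4,8,15-trienal
Product: 22 (6R,7S,9Z,13E,17Z)-10-({[tert-butyl(dimethyl)silyl]oxy}methyl)-7-ethenyl-18-iodo-2,6,14-trimethylnonadeca-2,9,13,17-tetraen-6-ol
Conditions: Ph3P(CH2CH3)I, nBuLi, THF; I2, −78 °C; NaN(SiMe3)2; then 21, −78 → −20 °C
Reagents that add atoms: ethyltriphenylphosphonium iodide CC[P+](c1ccccc1)(c1ccccc1)c1ccccc1.[I-]; iodine II
Why: The Stork–Zhao-type Wittig olefination with the α-iodo ylide gives the (Z)-2-iodoalkene through the kinetically favoured cis-oxaphosphetane, which sets the 11Z geometry.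

Step 18
Reactants: 22 (6R,7S,9Z,13E,17Z)-10-({[tert-butyl(dimethyl)silyl]oxy}methyl)-7-ethenyl-18-iodo-2,6,14-trimethylnonadeca-2,9,13,17-tetraen-6-ol
Product: 24 (2R)-2-[(1R,3Z,7E,11Z)-4-({[tert-butyl(dimethyl)silyl]oxy}methyl)-8,12-dimethylcyclotetradeca-3,7,11-trien-1-yl]-6-methylhept-5-en-2-ol, via B-alkyl-9-BBN borane 23 (not isolated)
Conditions: 9-BBN-H (2.2 equiv), THF, rt; then PdCl2(dppf) (10 mol %), AsPh3, Cs2CO3, DMF/THF/H2O, high dilution, 50 °C
Reagents that add atoms: none
Why: 9-BBN-H hydroborates only the monosubstituted vinyl group (anti-Markovnikov), and the B-alkyl borane then closes the 14-membered ring by intramolecular B-alkyl Suzuki–Miyaura coupling with the vinyl iodide with retention of the Z geometry.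

Step 19
Reactants: 24 (2R)-2-[(1R,3Z,7E,11Z)-4-({[tert-butyl(dimethyl)silyl]oxy}methyl)-8,12-dimethylcyclotetradeca-3,7,11-trien-1-yl]-6-methylhept-5-en-2-ol
Product: 25 (2R)-2-[(1R,3Z,7E,11Z)-4-(hydroxymethyl)-8,12-dimethylcyclotetradeca-3,7,11-trien-1-yl]-6-methylhept-5-en-2-ol
Conditions: Bu4NF, THF, rt
Reagents that add atoms: none
Why: Fluoride-mediated desilylation cleaves the Si–O bond of the primary silyl ether and releases the allylic alcohol, leaving both stereocentres and all three alkene geometries intact.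

**Compound list**
1 | (R)-(−)-linalool, (3R)-3,7-dimethylocta-1,6-dien-3-ol | CC(C)=CCC[C@@](C)(O)C=C | starting material
2 | (1R)-1-methylcyclopent-2-en-1-ol | C1C[C@@](C)(O)C=C1 | intermediate
3 | (1R)-1-(2-bromo-1-ethoxyethoxy)-1-methylcyclopent-2-ene (both acetal epimers) | C1C[C@@](C)(OC(CBr)OCC)C=C1 | intermediate
4 | (4R)-4-(2-bromo-1-ethoxyethoxy)-4-methylcyclopent-2-en-1-one (both acetal epimers) | O=C1C[C@@](C)(OC(CBr)OCC)C=C1 | intermediate
5 | (3aS,6aR)-2-ethoxy-6a-methylhexahydro-2H-cyclopenta[b]furan-5(3H)-one (cis-fused; both C2 epimers) | O=C1C[C@@]2(C)OC(OCC)C[C@H]2C1 | intermediate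
6 | {[(3aS,6aR)-2-ethoxy-6a-methyl-3,3a,6,6a-tetrahydro-2H-cyclopenta[b]furan-5-yl]oxy}trimethylsilane | C[Si](C)(C)OC1=C[C@@H]2CC(OCC)O[C@]2(C)C1 | intermediate
7 | 2-[(2R,3R)-5-ethoxy-3-formyl-2-methyloxolan-2-yl]acetic acid | OC(=O)C[C@@]1(C)OC(OCC)C[C@H]1C=O | intermediate
8 | 2-[(2R,3S)-5-ethoxy-3-ethenyl-2-methyloxolan-2-yl]acetic acid | OC(=O)C[C@@]1(C)OC(OCC)C[C@H]1C=C | intermediate
9 | 2-[(2R,3S)-5-ethoxy-3-ethenyl-2-methyloxolan-2-yl]ethan-1-ol | OCC[C@@]1(C)OC(OCC)C[C@H]1C=C | intermediate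
10 | (2R,3S)-5-ethoxy-3-ethenyl-2-(2-iodoethyl)-2-methyloxolane | ICC[C@@]1(C)OC(OCC)C[C@H]1C=C | intermediate
11 | (2R,3S)-5-ethoxy-3-ethenyl-2-methyl-2-(4-methylpent-3-en-1-yl)oxolane | CC(C)=CCC[C@@]1(C)OC(OCC)C[C@H]1C=C | intermediate
12 | (4S,5R)-4-ethenyl-5-methyl-5-(4-methylpent-3-en-1-yl)oxolan-2-ol (both anomers) | CC(C)=CCC[C@@]1(C)OC(O)C[C@H]1C=C | intermediate
13 | 2-bromoprop-2-en-1-ol | OCC(Br)=C | starting material
14 | [(2-bromoprop-2-en-1-yl)oxy](tert-butyl)dimethylsilane | C=C(Br)CO[Si](C)(C)C(C)(C)C | intermediate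
15 | dichloro{3-[(tert-butyldimethylsilyl)oxy]prop-1-en-2-yl}chromium | C=C([Cr](Cl)Cl)CO[Si](C)(C)C(C)(C)C | intermediate
16 | (5S,6R)-2-({[tert-butyl(dimethyl)silyl]oxy}methyl)-5-ethenyl-6,10-dimethylundeca-1,9-diene-3,6-diol (both C3 epimers) | CC(C)=CCC[C@@](C)(O)[C@H](C=C)CC(O)C(=C)CO[Si](C)(C)C(C)(C)C | intermediate
17 | ethyl (4Z,7S,8R)-4-({[tert-butyl(dimethyl)silyl]oxy}methyl)-7-ethenyl-8-hydroxy-8,12-dimethyltrideca-4,11-dienoate | CC(C)=CCC[C@@](C)(O)[C@H](C=C)C/C=C(\CO[Si](C)(C)C(C)(C)C)CCC(=O)OCC | intermediate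
18 | (4Z,7S,8R)-4-({[tert-butyl(dimethyl)silyl]oxy}methyl)-7-ethenyl-8-hydroxy-8,12-dimethyltrideca-4,11-dienal | CC(C)=CCC[C@@](C)(O)[C@H](C=C)C/C=C(\CO[Si](C)(C)C(C)(C)C)CCC=O | intermediate
19 | (6Z,9S,10R)-6-({[tert-butyl(dimethyl)silyl]oxy}methyl)-9-ethenyl-2,10,14-trimethylpentadeca-1,6,13-triene-3,10-diol (both C3 epimers) | CC(C)=CCC[C@@](C)(O)[C@H](C=C)C/C=C(\CO[Si](C)(C)C(C)(C)C)CCC(O)C(C)=C | intermediate
20 | ethyl (4E,8Z,11S,12R)-8-({[tert-butyl(dimethyl)silyl]oxy}methyl)-11-ethenyl-12-hydroxy-4,12,16-trimethylheptadeca-4,8,15-trienoate | CC(C)=CCC[C@@](C)(O)[C@H](C=C)C/C=C(\CO[Si](C)(C)C(C)(C)C)CC/C=C(\C)CCC(=O)OCC | intermediate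
21 | (4E,8Z,11S,12R)-8-({[tert-butyl(dimethyl)silyl]oxy}methyl)-11-ethenyl-12-hydroxy-4,12,16-trimethylheptadeca-4,8,15-trienal | CC(C)=CCC[C@@](C)(O)[C@H](C=C)C/C=C(\CO[Si](C)(C)C(C)(C)C)CC/C=C(\C)CCC=O | intermediate
22 | (6R,7S,9Z,13E,17Z)-10-({[tert-butyl(dimethyl)silyl]oxy}methyl)-7-ethenyl-18-iodo-2,6,14-trimethylnonadeca-2,9,13,17-tetraen-6-ol | CC(C)=CCC[C@@](C)(O)[C@H](C=C)C/C=C(\CO[Si](C)(C)C(C)(C)C)CC/C=C(\C)CC/C=C(/C)I | intermediate
23 | (6R,7R,9Z,13E,17Z)-7-[2-(9-borabicyclo[3.3.1]nonan-9-yl)ethyl]-10-({[tert-butyl(dimethyl)silyl]oxy}methyl)-18-iodo-2,6,14-trimethylnonadeca-2,9,13,17-tetraen-6-ol | CC(C)=CCC[C@@](C)(O)[C@H](CCB1C2CCCC1CCC2)C/C=C(\CO[Si](C)(C)C(C)(C)C)CC/C=C(\C)CC/C=C(/C)I | intermediate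
24 | (2R)-2-[(1R,3Z,7E,11Z)-4-({[tert-butyl(dimethyl)silyl]oxy}methyl)-8,12-dimethylcyclotetradeca-3,7,11-trien-1-yl]-6-methylhept-5-en-2-ol | CC(C)=CCC[C@@](C)(O)[C@H]1C/C=C(\CO[Si](C)(C)C(C)(C)C)CC/C=C(\C)CC/C=C(/C)CC1 | intermediate
25 | (2R)-2-[(1R,3Z,7E,11Z)-4-(hydroxymethyl)-8,12-dimethylcyclotetradeca-3,7,11-trien-1-yl]-6-methylhept-5-en-2-ol | CC(C)=CCC[C@@](C)(O)[C@H]1C/C=C(\CO)CC/C=C(\C)CC/C=C(/C)CC1 | target

**Step count and risks**
Total steps: 19. Longest linear sequence: 18 (1 → 25 through steps 1–10 and 12–19; step 11 prepares fragment 14).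

The three steps most likely to fail:

Step 3, the allylic oxidation of the acid-labile tertiary allylic acetal 3, may give low yield or partial trapping of the allyl radical at the wrong terminus. The fallback sets out from 3 and replaces the one-step radical oxidation by a two-stage hydroxylation–oxidation. SeO2 with tBuOOH (pyridine-buffered, CH2Cl2) hydroxylates the allylic CH2 regiospecifically by an ene reaction followed by a [2,3]-shift, giving (4R)-4-(2-bromo-1-ethoxyethoxy)-4-methylcyclopent-2-en-1-ol F1. MnO2 in CH2Cl2 then oxidizes this allylic alcohol, and the fallback returns to the route at 4.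

Step 7, the basic Wittig methylenation of aldehyde-acid 7, risks epimerization at C1 or β-elimination of the ring oxygen. The fallback sets out from 7 and removes both the free acid and the basic ylide. Me3SiCHN2 in toluene/MeOH gives methyl 2-[(2R,3R)-5-ethoxy-3-formyl-2-methyloxolan-2-yl]acetate F2. The non-basic titanium methylidene from the Tebbe reagent Cp2TiCH2ClAlMe2 (THF, pyridine, −40 °C) methylenates the aldehyde faster than the ester and gives methyl 2-[(2R,3S)-5-ethoxy-3-ethenyl-2-methyloxolan-2-yl]acetate F3. LiAlH4 reduction of F3 returns to the route at 9.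

Step 18, the B-alkyl Suzuki macrocyclization, may give oligomers or protodeboronation instead of the 14-membered ring. The fallback sets out from ester 20 and closes the ring by an intramolecular Wittig reaction that forms C11=C12 instead.
- Hydroboration of the vinyl group with 9-BBN-H and oxidation with NaBO3 gives ethyl (4E,8Z,11S,12R)-8-({[tert-butyl(dimethyl)silyl]oxy}methyl)-12-hydroxy-11-(2-hydroxyethyl)-4,12,16-trimethylheptadeca-4,8,15-trienoate F4.
- PPh3/I2/imidazole gives the primary iodide ethyl (4E,8Z,11S,12R)-8-({[tert-butyl(dimethyl)silyl]oxy}methyl)-12-hydroxy-11-(2-iodoethyl)-4,12,16-trimethylheptadeca-4,8,15-trienoate F5.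
- Alkylation of ethylidenetriphenylphosphorane (from Ph3P(CH2CH3)Br and nBuLi) with F5 gives the secondary phosphonium salt {5-[(1R)-1-hydroxy-1,5-dimethylhex-4-en-1-yl]-…-ethyl ester chain}-(butan-2-yl)triphenylphosphonium iodide F6, that is, 20 with its vinyl group replaced by CH2CH2CH(CH3)PPh3+ I−.
- iBu2AlH at −78 °C reduces the ester to the corresponding C11 aldehyde phosphonium iodide F7.
- KN(SiMe3)2 in THF under high dilution closes the ring by intramolecular Wittig olefination. Z is expected to predominate for the non-stabilized ylide, and the E isomer would be removed by chromatography. The fallback returns to the route at 24.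

Further compounds
F1 | step 3 | (4R)-4-(2-bromo-1-ethoxyethoxy)-4-methylcyclopent-2-en-1-ol (both C1 and acetal epimers) | OC1C[C@@](C)(OC(CBr)OCC)C=C1
F2 | step 7 | methyl 2-[(2R,3R)-5-ethoxy-3-formyl-2-methyloxolan-2-yl]acetate | COC(=O)C[C@@]1(C)OC(OCC)C[C@H]1C=O
F3 | step 7 | methyl 2-[(2R,3S)-5-ethoxy-3-ethenyl-2-methyloxolan-2-yl]acetate | COC(=O)C[C@@]1(C)OC(OCC)C[C@H]1C=C
F4 | step 18 | ethyl (4E,8Z,11S,12R)-8-({[tert-butyl(dimethyl)silyl]oxy}methyl)-12-hydroxy-11-(2-hydroxyethyl)-4,12,16-trimethylheptadeca-4,8,15-trienoate | CC(C)=CCC[C@@](C)(O)[C@H](CCO)C/C=C(\CO[Si](C)(C)C(C)(C)C)CC/C=C(\C)CCC(=O)OCC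
F5 | step 18 | ethyl (4E,8Z,11S,12R)-8-({[tert-butyl(dimethyl)silyl]oxy}methyl)-12-hydroxy-11-(2-iodoethyl)-4,12,16-trimethylheptadeca-4,8,15-trienoate | CC(C)=CCC[C@@](C)(O)[C@H](CCI)C/C=C(\CO[Si](C)(C)C(C)(C)C)CC/C=C(\C)CCC(=O)OCC
F6 | step 18 | secondary phosphonium iodide: 20 with the vinyl group replaced by CH2CH2CH(CH3)PPh3+ I− (both epimers at the P-bearing carbon) | CC(C)=CCC[C@@](C)(O)[C@H](CCC(C)[P+](c1ccccc1)(c1ccccc1)c1ccccc1)C/C=C(\CO[Si](C)(C)C(C)(C)C)CC/C=C(\C)CCC(=O)OCC.[I-]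
F7 | step 18 | aldehyde phosphonium iodide: F6 with the ethyl ester reduced to the C11 aldehyde | CC(C)=CCC[C@@](C)(O)[C@H](CCC(C)[P+](c1ccccc1)(c1ccccc1)c1ccccc1)C/C=C(\CO[Si](C)(C)C(C)(C)C)CC/C=C(\C)CCC=O.[I-]
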